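**Retrosynthetic overview**

- The strategy rests on the cyclohexane ring: with C3 as a ketone, C1(OH)(CO2H)–C2H2–C3(=O) is a β-hydroxy ketone (aldol) unit, and the trans C4/C5 diol has the configuration of (2S,3S)-tartrate.
- The malonyl ester (O4) and the caffeoyl ester (O5) are removed first, leaving a quinate with O3 silylated; the axial O3 hydroxyl comes from reduction of a 3-dehydroquinate 4,5-acetonide.
- C1–C2 is then disconnected by an intramolecular aldol, opening the only ring to a chain with a methyl ketone (C2, C3) and a 2-oxo ester (C1) on a trans-dioxolane (C4, C5).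
- The chain comes from diethyl D-tartrate: C5–C6 by triflate displacement with a dithiane-masked tert-butyl glyoxylate anion, the methyl ketone through a Weinreb amide.
- One ring is formed, the carbocycle, in the aldol step.

Key step: step 9

Remark: quinic acid numbering is used for the carbocycle (C1 bears the carboxyl; O3 is the free axial hydroxyl, O4 carries the malonyl group, O5 the caffeoyl group), so the target is read as 5-O-(E)-caffeoyl-4-O-malonyl-(−)-quinic acid.

**Route**

Step 1
Reactants: 1 diethyl D-tartrate, (2S,3S)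
Product: 2 diethyl (4S,5S)-2,2-dimethyl-1,3-dioxolane-4,5-dicarboxylate
Conditions: 2-methoxypropene (1.5 equiv), pyridinium p-toluenesulfonate (5 mol %), CH2Cl2, 0 °C to rt
Reagents that add atoms: 2-methoxypropene, COC(C)=C
Why: Acid-catalysed acetalisation with an enol ether (acetonide formation) of the threo-diol gives the unstrained trans-4,5-disubstituted dioxolane and leaves both stereocentres, the future C4 and C5, unchanged.

Step 2
Reactants: 2 diethyl (4S,5S)-2,2-dimethyl-1,3-dioxolane-4,5-dicarboxylate
Product: 3 ethyl (4S,5R)-5-(hydroxymethyl)-2,2-dimethyl-1,3-dioxolane-4-carboxylate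
Conditions: NaBH4 (0.55 equiv), EtOH, 0 °C to rt; unreacted 2 recycled
Reagents that add atoms: none
Why: Partial borohydride reduction of an α-alkoxy ester: the two esters of C2-symmetric 2 are equivalent, so no site selectivity is needed, and sub-stoichiometric hydride at 0 °C should stop largely at the mono-alcohol, with diol and recovered diester separable and no stereocentre touched.

Step 3
Reactants: 3 ethyl (4S,5R)-5-(hydroxymethyl)-2,2-dimethyl-1,3-dioxolane-4-carboxylate
Product: 4 ethyl (4S,5R)-2,2-dimethyl-5-{[(trifluoromethanesulfonyl)oxy]methyl}-1,3-dioxolane-4-carboxylate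
Conditions: Tf2O (1.1 equiv), pyridine (1.5 equiv), CH2Cl2, −78 to −20 °C; used crude
Reagents that add atoms: trifluoromethanesulfonic anhydride, O=S(=O)(OS(=O)(=O)C(F)(F)F)C(F)(F)F
Why: Triflation of the primary alcohol under pyridine buffering (O-sulfonylation) gives a leaving group reactive enough for displacement at low temperature next to the oxygenated carbon, and neither stereocentre is involved.

Step 4
Reactants: 5 1,3-dithiane
Product: 8 tert-butyl 1,3-dithiane-2-carboxylate, via 2-lithio-1,3-dithiane 6 (not isolated), via lithium ester enolate 7 (not isolated)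
Conditions: n-BuLi (1.0 equiv), THF, −30 °C; Boc2O (0.5 equiv), −78 °C; aq NH4Cl; 5 recovered
Reagents that add atoms: di-tert-butyl dicarbonate, CC(C)(C)OC(=O)OC(=O)OC(C)(C)C
Why: Corey–Seebach lithiation of 1,3-dithiane followed by C-acylation with Boc2O; because ester 8 is far more acidic than 5, the second equivalent of 6 is planned to convert it into lithium enolate 7, which protects the ester carbonyl from addition of further 6 until the aqueous quench returns 8.

Step 5
Reactants: 8 tert-butyl 1,3-dithiane-2-carboxylate; 4 ethyl (4S,5R)-2,2-dimethyl-5-{[(trifluoromethanesulfonyl)oxy]methyl}-1,3-dioxolane-4-carboxylate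
Product: 10 ethyl (4S,5R)-5-{[2-(tert-butoxycarbonyl)-1,3-dithian-2-yl]methyl}-2,2-dimethyl-1,3-dioxolane-4-carboxylate, via sodium ester enolate 9 (not isolated)
Conditions: NaN(SiMe3)2 (1.05 equiv), THF, −78 °C; then 4 (1.0 equiv), −78 to −20 °C
Reagents that add atoms: none
Why: SN2 alkylation of a sulfur-stabilised sodium ester enolate (a masked tert-butyl glyoxylate acyl anion, Corey–Seebach umpolung) with a primary triflate forms C5–C6; the soft, weakly basic enolate should displace triflate faster than it removes the ester α-hydrogen of 4, and no stereocentre is touched.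

Step 6
Reactants: 10 ethyl (4S,5R)-5-{[2-(tert-butoxycarbonyl)-1,3-dithian-2-yl]methyl}-2,2-dimethyl-1,3-dioxolane-4-carboxylate
Product: 11 tert-butyl 2-{[(4R,5S)-5-[methoxy(methyl)carbamoyl]-2,2-dimethyl-1,3-dioxolan-4-yl]methyl}-1,3-dithiane-2-carboxylate
Conditions: MeNHOMe·HCl (1.5 equiv), i-PrMgCl (3.0 equiv), THF, −20 to 0 °C
Reagents that add atoms: N,O-dimethylhydroxylamine hydrochloride, CNOC.Cl
Why: Weinreb amide formation by aminolysis of the ethyl ester with the chloromagnesium amide of N,O-dimethylhydroxylamine; the tert-butyl ester on the quaternary dithiane carbon is too hindered to react, and the α-alkoxy stereocentre, should it enolise, returns to the favoured trans-dioxolane.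

Step 7
Reactants: 11 tert-butyl 2-{[(4R,5S)-5-[methoxy(methyl)carbamoyl]-2,2-dimethyl-1,3-dioxolan-4-yl]methyl}-1,3-dithiane-2-carboxylate
Product: 12 tert-butyl 2-{[(4R,5S)-5-acetyl-2,2-dimethyl-1,3-dioxolan-4-yl]methyl}-1,3-dithiane-2-carboxylate
Conditions: MeMgBr (1.5 equiv), THF, −20 to 0 °C; aq NH4Cl
Reagents that add atoms: methylmagnesium bromide, C[Mg]Br
Why: Weinreb ketone synthesis: the chelated tetrahedral magnesium intermediate prevents over-addition and releases the methyl ketone (C2–C3) only on quench, while the hindered tert-butyl ester and the dithiane are inert to MeMgBr at 0 °C.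

Step 8
Reactants: 12 tert-butyl 2-{[(4R,5S)-5-acetyl-2,2-dimethyl-1,3-dioxolan-4-yl]methyl}-1,3-dithiane-2-carboxylate
Product: 13 tert-butyl 3-[(4R,5S)-5-acetyl-2,2-dimethyl-1,3-dioxolan-4-yl]-2-oxopropanoate
Conditions: PhI(OCOCF3)2 (1.5 equiv), NaHCO3, MeCN–H2O (9:1), 0 °C, 10 min
Reagents that add atoms: water, O
Why: Oxidative dethioacetalisation with a hypervalent iodine reagent: sulfur is activated by PhI(OCOCF3)2, the ring opens to a thionium ion that water captures, and the bicarbonate buffer protects the acetonide and limits enolisation of the new 2-oxo ester during the short reaction time.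

Step 9
Reactants: 13 tert-butyl 3-[(4R,5S)-5-acetyl-2,2-dimethyl-1,3-dioxolan-4-yl]-2-oxopropanoate
Product: 15 tert-butyl 4,5-O-isopropylidene-3-dehydroquinate [tert-butyl (1R,4S,5R)-1-hydroxy-4,5-(isopropylidenedioxy)-3-oxocyclohexane-1-carboxylate], via enamine 14 (not isolated)
Conditions: pyrrolidine (0.2 equiv), AcOH (0.2 equiv), THF (0.02 M), 0 °C to rt
Reagents that add atoms: none
Why: Pyrrolidine condenses with the methyl ketone to give the less substituted enamine 14 (C2=C3), whose terminal carbon C2 adds to the strongly electrophilic, acid-activated C1 carbonyl of the 2-oxo ester, and hydrolysis of the resulting iminium ion returns the catalyst and the C3 ketone. The closest known reaction type is the amine-catalysed intramolecular enolendo aldol cyclisation of dicarbonyl compounds, together with enamine additions of ketones to 2-oxo esters. The carbocycle closes in a 6-(enolendo)-exo-trig mode through a chair in which the trans-dioxolane holds O4 and O5 equatorial. The new stereocentre C1 is controlled by that chair: the tert-butoxycarbonyl group should take the equatorial site and the developing hydroxyl the axial one (1R, hydroxyl cis to O4), and because the aldol is reversible the same epimer should also be the one that accumulates. The step needs the nucleophile to form at C2 and not at C4 or C6, which the substrate secures because the methyl group is the least hindered enamine site and because an enol or enamine at C4 or C6 could only close a four-membered ring and so returns 13. The buffered, weakly basic medium at low temperature is chosen to keep β-elimination of O5 from the C6 enol, dehydration of the aldol and epimerisation at C4 slow.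

Step 10
Reactants: 15 tert-butyl 4,5-O-isopropylidene-3-dehydroquinate
Product: 16 tert-butyl 4,5-O-isopropylidenequinate (1-OH and 3-OH free; 3-OH axial, cis to O4)
Conditions: LiBH(sec-Bu)3 (2.2 equiv), THF, −78 °C; aq NH4Cl
Reagents that add atoms: none
Why: Diastereoselective ketone reduction with a bulky trialkylborohydride: the trans-fused dioxolane locks the chair, the reagent adds from the equatorial direction (the axial face is further screened by the axial C1 oxygen) and so sets the axial O3 hydroxyl cis to O4 (3R, as in quinic acid), the second equivalent covering the free tertiary hydroxyl.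

Step 11
Reactants: 16 tert-butyl 4,5-O-isopropylidenequinate
Product: 17 tert-butyl 3-O-(tert-butyldimethylsilyl)-4,5-O-isopropylidenequinate
Conditions: TBSCl (1.5 equiv), imidazole (3 equiv), 4-(dimethylamino)pyridine (cat.), DMF, 40 °C
Reagents that add atoms: tert-butyldimethylsilyl chloride, CC(C)(C)[Si](C)(C)Cl
Why: Chemoselective silyl ether formation at the only secondary hydroxyl: TBSCl–imidazole does not silylate the tertiary C1 hydroxyl, and the weakly basic medium leaves the strained acetonide intact.

Step 12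
Reactants: 17 tert-butyl 3-O-(tert-butyldimethylsilyl)-4,5-O-isopropylidenequinate
Product: 18 tert-butyl 3-O-(tert-butyldimethylsilyl)quinate (1-OH, 4-OH and 5-OH free)
Conditions: AcOH–THF–H2O (3:1:1), rt
Reagents that add atoms: none
Why: Selective acetal hydrolysis: the trans-fused dioxolane on the cyclohexane is strained and should hydrolyse in dilute acetic acid at room temperature, conditions under which a secondary TBS ether and a tert-butyl ester are stable.

Step 13
Reactants: 19 caffeic acid
Product: 21 (E)-3-[3,4-bis(methoxymethoxy)phenyl]prop-2-enoic acid, via MOM ester 20 (not isolated)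
Conditions: MOMCl (3.5 equiv), i-Pr2NEt (4.5 equiv), CH2Cl2, 0 °C to rt; then LiOH, THF–H2O, rt; cold dilute HCl to pH 4
Reagents that add atoms: chloromethyl methyl ether, COCCl; lithium hydroxide, [Li+].[OH-]
Why: O-Alkylation of both phenols and the carboxylate with MOMCl, then acyl–oxygen saponification of the labile MOM ester by hydroxide, leaves the base-stable aryl MOM ethers, which the final acid treatment removes.

Step 14
Reactants: 18 tert-butyl 3-O-(tert-butyldimethylsilyl)quinate; 21 (E)-3-[3,4-bis(methoxymethoxy)phenyl]prop-2-enoic acid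
Product: 22 tert-butyl 5-O-[(E)-3,4-bis(methoxymethoxy)cinnamoyl]-3-O-(tert-butyldimethylsilyl)quinate
Conditions: 21 (1.05 equiv), EDC·HCl (1.3 equiv), 4-(dimethylamino)pyridine (0.2 equiv), CH2Cl2, −10 °C to rt
Reagents that add atoms: none
Why: Steglich esterification through the bulky acylpyridinium ion should select the equatorial O5 hydroxyl, flanked only by the C6 methylene, over O4, which is screened by the axial O3 silyl ether, and over the tertiary C1 hydroxyl; the O5 ester is also the less crowded regioisomer should acyl migration occur.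

Step 15
Reactants: 22 tert-butyl 5-O-[(E)-3,4-bis(methoxymethoxy)cinnamoyl]-3-O-(tert-butyldimethylsilyl)quinate; 23 Meldrum's acid
Product: 24 tert-butyl 5-O-[(E)-3,4-bis(methoxymethoxy)cinnamoyl]-4-O-(carboxyacetyl)-3-O-(tert-butyldimethylsilyl)quinate
Conditions: 23 (1.5 equiv), toluene, 90 °C
Reagents that add atoms: none
Why: Ring-opening alcoholysis of Meldrum's acid by the remaining secondary hydroxyl gives the malonic acid half ester directly with loss of acetone, under neutral thermal conditions that avoid base-promoted acyl migration and leave the silyl, MOM and tert-butyl groups untouched.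

Step 16
Reactants: 24 tert-butyl 5-O-[(E)-3,4-bis(methoxymethoxy)cinnamoyl]-4-O-(carboxyacetyl)-3-O-(tert-butyldimethylsilyl)quinate
Product: 25 5-O-(E)-caffeoyl-4-O-malonyl-(−)-quinic acid (target)
Conditions: TFA–CH2Cl2–H2O (10:10:1), 0 °C to rt; reversed-phase purification under acidic eluent
Reagents that add atoms: none
Why: Global acidolysis: TFA cleaves the tert-butyl ester (loss of isobutene), the aryl MOM acetals and, with water present, the secondary TBS ether, while the caffeate and malonate esters are stable to acid and acyl migration is slow in strongly acidic medium.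

**Compound list**

1 | diethyl D-tartrate, (2S,3S) | CCOC(=O)[C@@H](O)[C@H](O)C(=O)OCC | starting material
2 | diethyl (4S,5S)-2,2-dimethyl-1,3-dioxolane-4,5-dicarboxylate | CCOC(=O)[C@H]1OC(C)(C)O[C@@H]1C(=O)OCC | intermediate
3 | ethyl (4S,5R)-5-(hydroxymethyl)-2,2-dimethyl-1,3-dioxolane-4-carboxylate | CCOC(=O)[C@H]1OC(C)(C)O[C@@H]1CO | intermediate
4 | ethyl (4S,5R)-2,2-dimethyl-5-{[(trifluoromethanesulfonyl)oxy]methyl}-1,3-dioxolane-4-carboxylate | CCOC(=O)[C@H]1OC(C)(C)O[C@@H]1COS(=O)(=O)C(F)(F)F | intermediate
5 | 1,3-dithiane | C1CSCSC1 | starting material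
6 | 2-lithio-1,3-dithiane | [Li]C1SCCCS1 | intermediate
7 | lithium enolate of tert-butyl 1,3-dithiane-2-carboxylate | [Li+].[O-]C(OC(C)(C)C)=C1SCCCS1 | intermediate
8 | tert-butyl 1,3-dithiane-2-carboxylate | CC(C)(C)OC(=O)C1SCCCS1 | intermediate
9 | sodium enolate of tert-butyl 1,3-dithiane-2-carboxylate | [Na+].[O-]C(OC(C)(C)C)=C1SCCCS1 | intermediate
10 | ethyl (4S,5R)-5-{[2-(tert-butoxycarbonyl)-1,3-dithian-2-yl]methyl}-2,2-dimethyl-1,3-dioxolane-4-carboxylate | CCOC(=O)[C@H]1OC(C)(C)O[C@@H]1CC1(C(=O)OC(C)(C)C)SCCCS1 | intermediate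
11 | tert-butyl 2-{[(4R,5S)-5-[methoxy(methyl)carbamoyl]-2,2-dimethyl-1,3-dioxolan-4-yl]methyl}-1,3-dithiane-2-carboxylate | CON(C)C(=O)[C@H]1OC(C)(C)O[C@@H]1CC1(C(=O)OC(C)(C)C)SCCCS1 | intermediate
12 | tert-butyl 2-{[(4R,5S)-5-acetyl-2,2-dimethyl-1,3-dioxolan-4-yl]methyl}-1,3-dithiane-2-carboxylate | CC(=O)[C@H]1OC(C)(C)O[C@@H]1CC1(C(=O)OC(C)(C)C)SCCCS1 | intermediate
13 | tert-butyl 3-[(4R,5S)-5-acetyl-2,2-dimethyl-1,3-dioxolan-4-yl]-2-oxopropanoate | CC(=O)[C@H]1OC(C)(C)O[C@@H]1CC(=O)C(=O)OC(C)(C)C | intermediate
14 | tert-butyl 3-{(4R,5R)-2,2-dimethyl-5-[1-(pyrrolidin-1-yl)ethenyl]-1,3-dioxolan-4-yl}-2-oxopropanoate (enamine) | C=C(N1CCCC1)[C@H]2OC(C)(C)O[C@@H]2CC(=O)C(=O)OC(C)(C)C | intermediate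
15 | tert-butyl 4,5-O-isopropylidene-3-dehydroquinate, (1R,4S,5R) | CC1(C)O[C@@H]2C(=O)C[C@@](O)(C(=O)OC(C)(C)C)C[C@H]2O1 | intermediate
16 | tert-butyl 4,5-O-isopropylidenequinate | CC1(C)O[C@@H]2[C@H](O)C[C@@](O)(C(=O)OC(C)(C)C)C[C@H]2O1 | intermediate
17 | tert-butyl 3-O-(tert-butyldimethylsilyl)-4,5-O-isopropylidenequinate | CC1(C)O[C@@H]2[C@H](O[Si](C)(C)C(C)(C)C)C[C@@](O)(C(=O)OC(C)(C)C)C[C@H]2O1 | intermediate
18 | tert-butyl 3-O-(tert-butyldimethylsilyl)quinate | O[C@@H]1[C@H](O[Si](C)(C)C(C)(C)C)C[C@@](O)(C(=O)OC(C)(C)C)C[C@H]1O | intermediate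
19 | caffeic acid | O=C(O)/C=C/c1ccc(O)c(O)c1 | starting material
20 | methoxymethyl (E)-3-[3,4-bis(methoxymethoxy)phenyl]prop-2-enoate | COCOC(=O)/C=C/c1ccc(OCOC)c(OCOC)c1 | intermediate
21 | (E)-3-[3,4-bis(methoxymethoxy)phenyl]prop-2-enoic acid | OC(=O)/C=C/c1ccc(OCOC)c(OCOC)c1 | intermediate
22 | tert-butyl 5-O-[(E)-3,4-bis(methoxymethoxy)cinnamoyl]-3-O-(tert-butyldimethylsilyl)quinate | O[C@@H]1[C@H](O[Si](C)(C)C(C)(C)C)C[C@@](O)(C(=O)OC(C)(C)C)C[C@H]1OC(=O)/C=C/c1ccc(OCOC)c(OCOC)c1 | intermediate
23 | Meldrum's acid (2,2-dimethyl-1,3-dioxane-4,6-dione) | CC1(C)OC(=O)CC(=O)O1 | starting material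
24 | tert-butyl 5-O-[(E)-3,4-bis(methoxymethoxy)cinnamoyl]-4-O-(carboxyacetyl)-3-O-(tert-butyldimethylsilyl)quinate | OC(=O)CC(=O)O[C@@H]1[C@H](O[Si](C)(C)C(C)(C)C)C[C@@](O)(C(=O)OC(C)(C)C)C[C@H]1OC(=O)/C=C/c1ccc(OCOC)c(OCOC)c1 | intermediate
25 | 5-O-(E)-caffeoyl-4-O-malonyl-(−)-quinic acid | O=C(O)CC(=O)O[C@@H]1[C@H](O)C[C@@](O)(C(=O)O)C[C@H]1OC(=O)/C=C/c1ccc(O)c(O)c1 | target

**Step count**

Total: 16 steps. Longest linear sequence: 14 steps (steps 1–3, 5–12 and 14–16, from diethyl D-tartrate); steps 4 and 13 prepare the two side components.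

**Steps most likely to fail**

Step 9 (key aldol). The enol or enamine on the 2-oxo ester side may expel the C5 oxygen and open the dioxolane. The β-hydroxy ketone may also dehydrate to the enone, facial control at C1 may be incomplete, and C4 may epimerise slowly toward the cis-fused acetonide. The fallback generates the C2 nucleophile regiospecifically and without base. It sets out from Weinreb amide 11: bromomethyllithium made in situ (CH2Br2, MeLi, THF, −78 °C) should give the bromomethyl ketone tert-butyl 2-{[(4R,5S)-5-(bromoacetyl)-2,2-dimethyl-1,3-dioxolan-4-yl]methyl}-1,3-dithiane-2-carboxylate F1. PhI(OCOCF3)2 in buffered aqueous MeCN should then unmask the bromomethyl 2-oxo ester F2. Slow addition of SmI2 (2.2 equiv, THF, −78 °C) should reduce the C–Br bond to the trivalent samarium enolate F3 (not isolated), which should add to the chelated 2-oxo ester in a Reformatsky-type intramolecular aldol and, after aqueous NH4Cl, return to the route at 15.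

Step 14 (O5 caffeoylation). The acylation may lose regioselectivity between O5 and O4, over-acylate, or be followed by base-promoted acyl migration. The fallback makes O5 the only secondary hydroxyl. It sets out from 16: acid-catalysed equilibration (acetone, 2,2-dimethoxypropane, p-TsOH cat., rt) should move the strained trans-acetonide to the cis-3,4 positions, giving tert-butyl 3,4-O-isopropylidenequinate F4. Steglich esterification with 21 should give the 5-O-ester F5, and warm aqueous AcOH should hydrolyse the acetonide to the 3,4-diol F6. Bu2SnO (toluene, reflux) should form the 3,4-O-dibutylstannylene acetal F7 (not isolated), which directs tert-butyl malonyl chloride to the equatorial O4 to give the mixed malonate F8. The acidolysis of step 16, which also cleaves the second tert-butyl ester, returns to the route at 25.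

Step 15 (malonylation). Acylation of the hindered O4 hydroxyl may be slow at a temperature where the tertiary C1 hydroxyl competes or the substrate degrades. The fallback uses a protected malonate donor at low temperature. It sets out from 22: carbodiimide coupling with tert-butyl hydrogen malonate (N,N'-diisopropylcarbodiimide, 4-(dimethylamino)pyridine cat., CH2Cl2, 0 °C) should give the 4-O-(tert-butyl malonyl) ester F9. The acidolysis of step 16 removes the additional tert-butyl ester and returns to the route at 25.

**Further compounds**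

F1 | step 9 | tert-butyl 2-{[(4R,5S)-5-(bromoacetyl)-2,2-dimethyl-1,3-dioxolan-4-yl]methyl}-1,3-dithiane-2-carboxylate | BrCC(=O)[C@H]1OC(C)(C)O[C@@H]1CC1(C(=O)OC(C)(C)C)SCCCS1
F2 | step 9 | tert-butyl 3-[(4R,5S)-5-(bromoacetyl)-2,2-dimethyl-1,3-dioxolan-4-yl]-2-oxopropanoate | BrCC(=O)[C@H]1OC(C)(C)O[C@@H]1CC(=O)C(=O)OC(C)(C)C
F3 | step 9 | diiodosamarium enolate of the methyl ketone of 13 | C=C(O[Sm](I)I)[C@H]1OC(C)(C)O[C@@H]1CC(=O)C(=O)OC(C)(C)C
F4 | step 14 | tert-butyl 3,4-O-isopropylidenequinate | CC1(C)O[C@@H]2[C@H](O1)C[C@@](O)(C(=O)OC(C)(C)C)C[C@H]2O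
F5 | step 14 | tert-butyl 5-O-[(E)-3,4-bis(methoxymethoxy)cinnamoyl]-3,4-O-isopropylidenequinate | CC1(C)O[C@@H]2[C@H](O1)C[C@@](O)(C(=O)OC(C)(C)C)C[C@H]2OC(=O)/C=C/c1ccc(OCOC)c(OCOC)c1
F6 | step 14 | tert-butyl 5-O-[(E)-3,4-bis(methoxymethoxy)cinnamoyl]quinate | O[C@@H]1[C@H](O)C[C@@](O)(C(=O)OC(C)(C)C)C[C@H]1OC(=O)/C=C/c1ccc(OCOC)c(OCOC)c1
F7 | step 14 | 3,4-O-dibutylstannylene acetal of F6 | CCCC[Sn]1(CCCC)O[C@@H]2[C@H](O1)C[C@@](O)(C(=O)OC(C)(C)C)C[C@H]2OC(=O)/C=C/c1ccc(OCOC)c(OCOC)c1
F8 | step 14 | tert-butyl 5-O-[(E)-3,4-bis(methoxymethoxy)cinnamoyl]-4-O-(3-tert-butoxy-3-oxopropanoyl)quinate | CC(C)(C)OC(=O)CC(=O)O[C@@H]1[C@H](O)C[C@@](O)(C(=O)OC(C)(C)C)C[C@H]1OC(=O)/C=C/c1ccc(OCOC)c(OCOC)c1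
F9 | step 15 | tert-butyl 5-O-[(E)-3,4-bis(methoxymethoxy)cinnamoyl]-4-O-(3-tert-butoxy-3-oxopropanoyl)-3-O-(tert-butyldimethylsilyl)quinate | CC(C)(C)OC(=O)CC(=O)O[C@@H]1[C@H](O[Si](C)(C)C(C)(C)C)C[C@@](O)(C(=O)OC(C)(C)C)C[C@H]1OC(=O)/C=C/c1ccc(OCOC)c(OCOC)c1
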